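**Assumption:** (2S)-eriodictyol of high ee and tert-butyl 2-methylbut-3-en-2-yl carbonate are taken as catalogue items (the carbonate is otherwise one step from 2-methylbut-3-en-2-ol and Boc2O). The route has not been run; conditions are drawn from analogous phenol chemistry.

## Retrosynthetic overview

1. Sigmoidin A ⇐ its 7-O-TIPS ether (buffered fluoride desilylation).
2. Both aryl–prenyl C–C bonds (C2'–CH2 and C5'–CH2) ⇐ double aromatic Claisen [3,3] rearrangement of the 3',4'-bis(1,1-dimethylallyl) ether. Each ether oxygen has only one free ortho carbon (C2' for O3', C5' for O4'), so the regiochemistry is forced.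
3. Bis-ether ⇐ Pd-catalysed O-tert-prenylation of the catechol of 7-O-TIPS-eriodictyol ⇐ (2S)-eriodictyol.
4. No ring is formed in the route: rings A, C and B and the C2 (S) stereocentre are bought intact in (2S)-eriodictyol. C2 is never a reacting centre, and conditions are kept neutral or weakly basic to avoid flavanone–chalcone racemisation.

## Route

**Step 1**
Reactants: 1, (2S)-eriodictyol [(2S)-2-(3,4-dihydroxyphenyl)-5,7-dihydroxychroman-4-one]; 2, triisopropylsilyl chloride
Product: 3, (2S)-2-(3,4-dihydroxyphenyl)-5-hydroxy-7-[(triisopropylsilyl)oxy]chroman-4-one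
Conditions: TIPSCl (1.05 equiv), imidazole (2.2 equiv), DMF, −20 → 0 °C, Ar
Reagents that add atoms: TIPSCl, CC(C)[Si](Cl)(C(C)C)C(C)C
Why: Selective phenol silylation: the 7-OH (vinylogous acid, pKa ≈ 7) is far more acidic than the catechol OHs (pKa ≈ 9–10) and the chelated 5-OH, so one equivalent of the bulky silyl chloride with a weak base should cap it first; C2 is untouched and imidazole at ≤0 °C is too weak to open the flavanone.

**Step 2**
Reactants: 3, 7-O-TIPS-eriodictyol; 4, tert-butyl 2-methylbut-3-en-2-yl carbonate
Product: 5, (2S)-5-hydroxy-2-[3,4-bis(2-methylbut-3-en-2-yloxy)phenyl]-7-[(triisopropylsilyl)oxy]chroman-4-one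
Conditions: 4 (2.5 equiv), Pd(PPh3)4 (5 mol %), 4 Å MS, degassed THF, 0 °C, Ar; stop at full conversion, quick chromatography on Et3N-deactivated silica
Reagents that add atoms: tert-butyl 2-methylbut-3-en-2-yl carbonate, C=CC(C)(C)OC(=O)OC(C)(C)C (delivers two C5H9 units; CO2 and t-BuOH are lost)
Why: Tsuji–Trost-type decarboxylative O-allylation: under kinetic control at low temperature the phenoxide attacks the more substituted terminus of the 1,1-dimethyl-π-allyl-Pd to give tertiary aryl ethers; the only base is transient t-BuO⁻ that is quenched at once by the phenol, so the chelated 5-OH, the TIPS ether and C2 are left alone.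

**Step 3**
Reactants: 5, bis(1,1-dimethylallyl) ether
Product: 6, (2S)-2-[3,4-dihydroxy-2,5-bis(3-methylbut-2-en-1-yl)phenyl]-5-hydroxy-7-[(triisopropylsilyl)oxy]chroman-4-one
Conditions: PhMe (0.02 M, degassed), 110 °C, sealed tube, Ar, base-washed glassware
Reagents that add atoms: none
Why: Double aromatic Claisen [3,3] rearrangement: each O–C(Me)2CH=CH2 unit delivers its terminal CH2 to the single free ortho carbon (O3' → C2', O4' → C5') with allylic transposition to a prenyl group, then re-aromatises to the catechol; the conditions are neutral and aprotic, so C2 is not touched.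

**Step 4**
Reactants: 6, 7-O-TIPS-sigmoidin A
Product: 7, sigmoidin A [(2S)-2-[3,4-dihydroxy-2,5-bis(3-methylbut-2-en-1-yl)phenyl]-5,7-dihydroxychroman-4-one]
Conditions: TBAF/AcOH (1:1, 1.2 equiv), THF, 0 °C, Ar
Reagents that add atoms: none
Why: Fluoride cleavage of an aryl silyl ether whose phenoxide is an excellent leaving group; the acetic acid buffer keeps the medium non-basic (no chalcone opening or racemisation) and non-acidic (no chroman formation from the ortho-prenyl phenols).

The ee of 7 should be confirmed by chiral HPLC against a racemised sample.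

## Compound list

1 | (2S)-eriodictyol | Oc1ccc([C@@H]2CC(=O)c3c(O)cc(O)cc3O2)cc1O | starting material
2 | triisopropylsilyl chloride | CC(C)[Si](Cl)(C(C)C)C(C)C | starting material (reagent)
3 | (2S)-2-(3,4-dihydroxyphenyl)-5-hydroxy-7-(triisopropylsilyloxy)chroman-4-one | Oc1ccc([C@@H]2CC(=O)c3c(O)cc(O[Si](C(C)C)(C(C)C)C(C)C)cc3O2)cc1O | intermediate
4 | tert-butyl 2-methylbut-3-en-2-yl carbonate | C=CC(C)(C)OC(=O)OC(C)(C)C | starting material (reagent)
5 | (2S)-5-hydroxy-2-[3,4-bis(2-methylbut-3-en-2-yloxy)phenyl]-7-(triisopropylsilyloxy)chroman-4-one | C=CC(C)(C)Oc1ccc([C@@H]2CC(=O)c3c(O)cc(O[Si](C(C)C)(C(C)C)C(C)C)cc3O2)cc1OC(C)(C)C=C | intermediate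
6 | (2S)-2-[3,4-dihydroxy-2,5-bis(3-methylbut-2-en-1-yl)phenyl]-5-hydroxy-7-(triisopropylsilyloxy)chroman-4-one | CC(C)=CCc1cc([C@@H]2CC(=O)c3c(O)cc(O[Si](C(C)C)(C(C)C)C(C)C)cc3O2)c(CC=C(C)C)c(O)c1O | intermediate
7 | sigmoidin A, (2S) | CC(C)=CCc1cc([C@@H]2CC(=O)c3c(O)cc(O)cc3O2)c(CC=C(C)C)c(O)c1O | target

## Summary

Total steps: 4. Longest linear sequence: 4.

**Three steps most likely to fail**

1. **Step 2 (bis-O-tert-prenylation).** Risks: the second tertiary ether forms next to the first and may be slow; over-reaction isomerises to linear O-prenyl ethers; some 5-O-alkylation or silyl transfer to the catecholate. Fallback: go iteratively — mono-etherify, Claisen, then etherify the remaining OH and Claisen again — so that no congested bis-tertiary ether is ever needed (two extra steps, same neutral chemistry).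

2. **Step 3 (double Claisen).** Risks: loss of isoprene from the tertiary ethers (giving mono- or unprenylated catechol), sluggish migration to the hindered C2', chroman formation, and some C2 erosion once the 4'-OH is free at 110 °C. Fallback: make the 3',4'-bis-O-allyl ether instead, which has no isoprene-loss channel; run the double Claisen to the 2',5'-diallyl catechol, then convert both allyl groups to prenyl by cross-metathesis with 2-methyl-2-butene (Grubbs II).

3. **Step 1 (selective 7-O-silylation).** Risks: competing catechol silylation or later silyl migration to the catechol. Fallback: protect by acidity-controlled alkylation instead, as the 7-O-MOM ether (MOMCl with one equivalent of i-Pr2NEt, so that essentially only the 7-phenoxide is alkylated); it cannot migrate and is removed last with dilute HCl/MeOH at ≤40 °C in place of fluoride.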